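## Retrosynthetic overview

1. The acetate goes on last. The 3-OAc/18-OH pattern comes from the free 3,18-diol through a cyclic orthoacetate.
2. The 2-substituted butadiene and the free 8-OH are both released from a δ-lactone (C13 carbonyl, O on C8) by vinyl addition and methylenation of C13.
3. Key disconnection: the lactone diol comes from an acyclic (2R,3R)-epoxy alcohol / E-alkene / Z-alkene / tert-butyl ester. One cationic cascade closes ring A, then ring B, then the lactone ring, and creates C4, C5, C10, C9 and C8.
4. The epoxy alcohol comes from the C17 triene ester by terminal SeO2 oxidation and asymmetric epoxidation, which sets C3.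
5. The triene ester comes from tert-butyl acetate and (2Z,6E)-farnesyl bromide. The latter comes from prenol (directed Z-lithiation) and geranyl bromide.

Assumption: the SMILES is taken literally as (3R,4S,5S,8S,9R,10R). This is an antipodal labdane with H9 on the same face as C20, so the side chain on C9 is axial. Labdane numbering is used throughout, and C18 is the equatorial CH2OH on C4.

## Route

Step 1
Reactants: 1 prenol (3-methylbut-2-en-1-ol); 2 geranyl bromide
Product: 4 (2Z,6E)-farnesol, via dilithiated prenol 3 (not isolated)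
Conditions: n-BuLi (2.1 equiv), TMEDA (2.1 equiv), Et2O/hexane, 0 °C to rt, 20 h; then 2 (0.9 equiv), THF, −78 °C to rt; H2O
Reagents that add atoms: none
Why: Alkoxide-directed allylic lithiation deprotonates only the methyl group cis to CH2OLi (O–Li···C chelate), so SN2 alkylation of that CH2Li terminus places the new chain cis to CH2OH (2Z) and leaves the 6E alkene of 2 untouched.

Step 2
Reactants: 4 (2Z,6E)-farnesol
Product: 5 (2Z,6E)-farnesyl bromide
Conditions: PBr3 (0.4 equiv), pyridine (cat.), Et2O, −10 °C, 30 min; used crude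
Reagents that add atoms: phosphorus tribromide, BrP(Br)Br
Why: PBr3 bromination (SN2 on the phosphite ester) of a primary allylic alcohol at low temperature proceeds without allylic transposition or Z/E leakage.

Step 3
Reactants: 5 (2Z,6E)-farnesyl bromide; 6 tert-butyl acetate
Product: 8 tert-butyl (4Z,8E)-5,9,13-trimethyltetradeca-4,8,12-trienoate, via lithium enolate of tert-butyl acetate 7 (not isolated)
Conditions: LiN(iPr)2 (1.2 equiv), THF, −78 °C; then 5, DMPU (2 equiv), −78 to −20 °C
Reagents that add atoms: none
Why: Ester enolate alkylation (SN2 at the primary allylic carbon) adds C12 and C13 with all alkene geometries retained, and the bulky tert-butyl ester suppresses Claisen self-condensation.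

Step 4
Reactants: 8 tert-butyl (4Z,8E)-5,9,13-trimethyltetradeca-4,8,12-trienoate
Product: 9 tert-butyl (4Z,8E,12E)-14-hydroxy-5,9,13-trimethyltetradeca-4,8,12-trienoate
Conditions: SeO2 (0.2 equiv), t-BuOOH (2.5 equiv, decane), salicylic acid (0.1 equiv), CH2Cl2, 0 °C to rt, stopped at about 60% conversion, 8 recycled
Reagents that add atoms: tert-butyl hydroperoxide, CC(C)(C)OO; selenium dioxide (oxygen carrier), O=[Se]=O
Why: Catalytic SeO2 allylic oxidation (ene reaction, then [2,3]-sigmatropic shift) prefers the terminal isopropylidene group and oxidises only its E-methyl, giving the E-allylic alcohol that later becomes the equatorial C18.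

Step 5
Reactants: 9 tert-butyl (4Z,8E,12E)-14-hydroxy-5,9,13-trimethyltetradeca-4,8,12-trienoate
Product: 10 tert-butyl (4Z,8E)-11-[(2R,3R)-3-(hydroxymethyl)-3-methyloxiran-2-yl]-5,9-dimethylundeca-4,8-dienoate
Conditions: Ti(OiPr)4 (10 mol %), D-(−)-diethyl tartrate (12 mol %), t-BuOOH (2 equiv, decane), 4 Å MS, CH2Cl2, −20 °C
Reagents that add atoms: tert-butyl hydroperoxide, CC(C)(C)OO
Why: Katsuki–Sharpless asymmetric epoxidation touches only the allylic-alcohol alkene, and the D-(−)-tartrate ligand delivers oxygen to the face that gives the (2R,3R)-epoxide, which fixes C3 as R.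

Step 6
Reactants: 10 tert-butyl (4Z,8E)-11-[(2R,3R)-3-(hydroxymethyl)-3-methyloxiran-2-yl]-5,9-dimethylundeca-4,8-dienoate
Product: 12 (3R,4S,5S,8S,9R,10R)-3,18-dihydroxy-14,15,16-trinorlabdan-13,8-olide (lactone diol), via dichloroaluminium alkoxide 11 (not isolated)
Conditions: MeAlCl2 (2.2 equiv, hexanes), CH2Cl2 (5 mM), −78 °C, 1 h, then −40 °C; aq. potassium sodium tartrate
Reagents that add atoms: none
Why: Proposed new method: the C18 hydroxyl becomes a dichloroaluminium alkoxide that chelates the epoxide and ionises its tertiary C4–O bond, and the chain then closes through an all-chair fold with anti addition across both alkenes (backside attack at C4 leaves the 3R C–O bond intact and equatorial and puts the former E-CH2OH equatorial, the 5(10)E alkene gives the trans ring A/ring B fusion, the 8(9)Z alkene forces C11 axial so that H9 is syn to C20, and the ester carbonyl, which from an axial C11 can reach C8 only along the equatorial line, closes the lactone and sheds isobutene), the closest known reaction types being the Lewis-acid epoxy-polyene cyclisation and the oxygen-terminated cyclisation of Z-homofarnesyl substrates to 9-epi bicycles.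

Step 7
Reactants: 12 lactone diol
Product: 15 (3R,4S,5S,8S,9R,10R)-labda-13(16),14-diene-3,8,18-triol, via bromomagnesium vinyl hemiketalate 13 (not isolated), via ring-opened vinyl ketone 14 (not isolated)
Conditions: CH2=CHMgBr (3.2 equiv), THF, −78 to −30 °C, 2 h; then Ph3P=CH2 (5 equiv, from Ph3PCH3Br and KOtBu in THF), −30 °C to rt, 12 h; H2O
Reagents that add atoms: vinylmagnesium bromide, C=C[Mg]Br; methyltriphenylphosphonium bromide, C[P+](c1ccccc1)(c1ccccc1)c1ccccc1.[Br-]
Why: Grignard mono-addition to a lactone stops at the cold tetrahedral hemiketalate because a tertiary alkoxide is a poor leaving group, and on warming the ring-opened enone is intercepted by Wittig methylenation, so C13 becomes the 2-position of the butadiene and the C8–O bond and its configuration are untouched.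

Step 8
Reactants: 15 (3R,4S,5S,8S,9R,10R)-labda-13(16),14-diene-3,8,18-triol
Product: 17 (3R,4S,5S,8S,9R,10R)-3-acetoxylabda-13(16),14-diene-8,18-diol (target), via cyclic methyl orthoacetate 16 (not isolated)
Conditions: MeC(OMe)3 (1.5 equiv), PPTS (5 mol %), CH2Cl2, rt; then AcOH/H2O 4:1, 0 °C, 20 min; cold neutral work-up
Reagents that add atoms: trimethyl orthoacetate, COC(C)(OC)OC; water, O
Why: Orthoester exchange engages only the 3,18-diol (the tertiary 8-OH is too hindered), and kinetic acid hydrolysis of the six-membered orthoester expels the less hindered primary alcohol, which leaves the acetyl group on the secondary O3 without changing any stereocentre.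

## Compound list

1 | prenol (3-methylbut-2-en-1-ol) | CC(C)=CCO | starting material
2 | geranyl bromide | CC(C)=CCC/C(C)=C/CBr | starting material
3 | dilithiated prenol, CH2Li cis to CH2OLi (not isolated) | [Li]C/C(C)=C\CO[Li] | intermediate
4 | (2Z,6E)-farnesol | CC(C)=CCC/C(C)=C/CC/C(C)=C\CO | intermediate
5 | (2Z,6E)-farnesyl bromide | CC(C)=CCC/C(C)=C/CC/C(C)=C\CBr | intermediate
6 | tert-butyl acetate | CC(=O)OC(C)(C)C | starting material
7 | lithium enolate of tert-butyl acetate (not isolated) | C=C(O[Li])OC(C)(C)C | intermediate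
8 | tert-butyl (4Z,8E)-5,9,13-trimethyltetradeca-4,8,12-trienoate | CC(C)=CCC/C(C)=C/CC/C(C)=C\CCC(=O)OC(C)(C)C | intermediate
9 | tert-butyl (4Z,8E,12E)-14-hydroxy-5,9,13-trimethyltetradeca-4,8,12-trienoate | OC/C(C)=C/CC/C(C)=C/CC/C(C)=C\CCC(=O)OC(C)(C)C | intermediate
10 | tert-butyl (4Z,8E)-11-[(2R,3R)-3-(hydroxymethyl)-3-methyloxiran-2-yl]-5,9-dimethylundeca-4,8-dienoate | OC[C@@]1(C)O[C@@H]1CC/C(C)=C/CC/C(C)=C\CCC(=O)OC(C)(C)C | intermediate
11 | dichloroaluminium alkoxide of 10 (not isolated) | Cl[Al](Cl)OC[C@@]1(C)O[C@@H]1CC/C(C)=C/CC/C(C)=C\CCC(=O)OC(C)(C)C | intermediate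
12 | (3R,4S,5S,8S,9R,10R)-3,18-dihydroxy-14,15,16-trinorlabdan-13,8-olide; trans-decalin, cis-fused δ-lactone, 3-OH and CH2OH equatorial | O=C1CC[C@@H]2[C@]3(C)CC[C@@H](O)[C@](C)(CO)[C@H]3CC[C@]2(C)O1 | intermediate
13 | tris(bromomagnesium) salt of the C13 vinyl hemiketal, ring stereocentres as in 12 (not isolated) | C=CC1(O[Mg]Br)CC[C@@H]2[C@]3(C)CC[C@@H](O[Mg]Br)[C@](C)(CO[Mg]Br)[C@H]3CC[C@]2(C)O1 | intermediate
14 | ring-opened C13 vinyl ketone as its tris(bromomagnesium) alkoxide, stereocentres as in 12 (not isolated) | C=CC(=O)CC[C@@H]1[C@]2(C)CC[C@@H](O[Mg]Br)[C@](C)(CO[Mg]Br)[C@H]2CC[C@]1(C)O[Mg]Br | intermediate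
15 | (3R,4S,5S,8S,9R,10R)-labda-13(16),14-diene-3,8,18-triol | C=CC(=C)CC[C@@H]1[C@]2(C)CC[C@@H](O)[C@](C)(CO)[C@H]2CC[C@]1(C)O | intermediate
16 | 3,18-O-(1-methoxyethylidene) derivative of 15, epimers at the orthoester carbon (not isolated) | C=CC(=C)CC[C@@H]1[C@]2(C)CC[C@H]3OC(C)(OC)OC[C@]3(C)[C@H]2CC[C@]1(C)O | intermediate
17 | (3R,4S,5S,8S,9R,10R)-3-acetoxylabda-13(16),14-diene-8,18-diol (CNP0313672.1) | C=CC(=C)CC[C@@H]1[C@]2(C)CC[C@@H](OC(C)=O)[C@](C)(CO)[C@H]2CC[C@]1(C)O | target

## Step count and risks

Total step count: 8. Longest linear sequence: 8 (from 1 and 2 to 17).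

**Step 6 (cascade).** The main dangers are proton loss at C8 before the ester closes, a stop after ring A, and a hydride shift at C4. The fallback sets out from 10 and comes back at 12. It replaces the cationic cascade with a radical one followed by a separate lactonisation.
- Cp2TiCl (trivalent titanium, made from Cp2TiCl2 and Mn dust, THF, rt) opens the epoxide homolytically at C4.
- Two 6-endo closures through the same chair–chair fold follow, and β-hydride loss from C8 gives tert-butyl 3,18-dihydroxy-14,15,16-trinorlabd-8(17)-en-13-oate F1.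
- CF3CO2H in CH2Cl2 at 0 °C then protonates the exocyclic alkene. The axial side-chain carboxyl closes onto C8 from the only face it can reach, giving 12.

**Step 7 (one-pot vinyl addition and methylenation).** The dangers are double addition of the Grignard reagent, conjugate addition of the ylide, and a hemiketalate that does not open. The fallback sets out from 12 and comes back at 15. It builds the diene from an alkyne instead of an enone.
- i-Bu2AlH (CH2Cl2, −78 °C) gives the lactol 14,15,16-trinorlabdane-13,8-lactol-3,18-diol F2.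
- Dimethyl 1-diazo-2-oxopropylphosphonate with K2CO3 in MeOH homologates the open hydroxy aldehyde to the terminal alkyne 15,16-dinorlabd-13-yne-3,8,18-triol F3.
- Enyne cross-metathesis under ethene (1 atm, second-generation Grubbs catalyst, CH2Cl2, rt) converts the alkyne directly into the 2-substituted butadiene of 15.

**Step 1 (dianion alkylation).** The dangers are attack through the internal carbon of the allyl dianion, SN2′ attack on 2, and halogen–metal exchange. The fallback sets out from 2 and comes back at 4. It fixes the Z alkene by stereoretentive cross-coupling.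
- The dianion of methyl acetoacetate (NaH, then n-BuLi, THF, 0 °C) is alkylated with 2 to give methyl (6E)-7,11-dimethyl-3-oxododeca-6,10-dienoate F4.
- Tf2O with aqueous Me4NOH in toluene at 0 °C gives the (E)-enol triflate methyl (2E,6E)-7,11-dimethyl-3-(trifluoromethylsulfonyloxy)dodeca-2,6,10-trienoate F5.
- MeMgBr with Fe(acac)3 (5 mol %, THF, −30 °C) replaces the triflate with retention to give methyl (2Z,6E)-farnesoate F6.
- i-Bu2AlH (CH2Cl2, −78 °C) reduces F6 to 4.

## Further compounds

F1 | step 6 | tert-butyl 3,18-dihydroxy-14,15,16-trinorlabd-8(17)-en-13-oate, spatial arrangement at C3, C4, C5, C9 and C10 as in 12 | CC(C)(C)OC(=O)CC[C@@H]1[C@]2(C)CC[C@@H](O)[C@](C)(CO)[C@H]2CCC1=C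
F2 | step 7 | 14,15,16-trinorlabdane-13,8-lactol-3,18-diol, ring stereocentres as in 12, anomers at C13 | OC1CC[C@@H]2[C@]3(C)CC[C@@H](O)[C@](C)(CO)[C@H]3CC[C@]2(C)O1
F3 | step 7 | 15,16-dinorlabd-13-yne-3,8,18-triol, stereocentres as in 15 | C#CCC[C@@H]1[C@]2(C)CC[C@@H](O)[C@](C)(CO)[C@H]2CC[C@]1(C)O
F4 | step 1 | methyl (6E)-7,11-dimethyl-3-oxododeca-6,10-dienoate | CC(C)=CCC/C(C)=C/CCC(=O)CC(=O)OC
F5 | step 1 | methyl (2E,6E)-7,11-dimethyl-3-(trifluoromethylsulfonyloxy)dodeca-2,6,10-trienoate | CC(C)=CCC/C(C)=C/CC/C(OS(=O)(=O)C(F)(F)F)=C\C(=O)OC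
F6 | step 1 | methyl (2Z,6E)-farnesoate | CC(C)=CCC/C(C)=C/CC/C(C)=C\C(=O)OC
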